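**Plan**
1. Cuts: (i) the four O–benzyl bonds of a fully benzylated precursor. (ii) Both C–C bonds at the exocyclic acyl carbon, C(acyl)–CH2 (chain) and C(acyl)–C2 (ring), so that this carbon is carbon monoxide. (iii) The aryl–CH2 bond, so that the eight CH2 groups are octa-1,7-diene.
2. Enabling feature: ring atom C2 of the cyclohexane-1,3-dione ring, flanked by C1=O and the enolic C3–O. It is the one nucleophilic carbon, so it is iodinated selectively. Once O3 is benzylated, C2–I is a plain alkenyl iodide whose crowded, O3-pushed Pd–C2 bond takes up CO before it meets the alkylborane.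
3. Forward order: the carbocycle is not built but obtained by partial hydrogenation of phloroglucinol, then O3 and O5 are benzylated and C2 is iodinated. Octa-1,7-diene is joined first to the catechol ring (hydroboration/Suzuki–Miyaura). After a second hydroboration it is joined to CO and the ring iodide in one operation, and one hydrogenolysis ends the route.
4. Stereochemistry: C5 is stereogenic only while C1 and C3 differ, and the O3-benzyl ether freezes that difference. The (5S)-iodide comes from a resolution whose antipode can be racemised and recycled. No later step touches C5 or the enol ether until the final neutral hydrogenolysis.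

Key step: step 7

Remark (assumption): in the free target, a proton shift across the tricarbonyl unit with rotation about C2–C(acyl), or passage through the symmetric enolate, exchanges C1 and C3 and so turns (5S) into (5R); it is assumed that the drawn (5S)-enol is wanted as first released, so it is unveiled only in the last step under neutral aprotic conditions, it should be handled cold and acid/base-free, and its configurational lifetime has to be determined.

**Step 1**
Reactants: 1 phloroglucinol (benzene-1,3,5-triol)
Product: 2 5-hydroxycyclohexane-1,3-dione (dihydrophloroglucinol, enolised in solution)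
Conditions: H2 (3–4 bar), 5 % Rh/Al2O3, NaOH (1.0 equiv), H2O, rt; then HCl to pH 3, 0 °C, EtOAc extraction
Reagents that add atoms: none
Why: Partial catalytic hydrogenation of a polyphenolate (the reaction type that turns resorcinol into dihydroresorcinol): the monoanion takes up one H2 through its keto tautomer and the delocalised 1,3-dionate so formed resists further reduction, so the ring with its 1,3,5-oxygen pattern and the C5 carbinol is obtained in one step (2 is achiral, its two carbonyl groups are enantiotopic).

**Step 2**
Reactants: 2 5-hydroxycyclohexane-1,3-dione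
Product: 3 rac-3-(benzyloxy)-5-hydroxycyclohex-2-en-1-one
Conditions: BnOH (3 equiv), p-TsOH·H2O (5 mol %), 4 Å MS, THF, rt
Reagents that add atoms: benzyl alcohol, OCc1ccccc1
Why: Acid-catalysed enol etherification of a cyclic 1,3-dione (a vinylogous Fischer esterification): only the vinylogous acid unit condenses with BnOH, the secondary C5–OH stays free, room temperature keeps acid-induced dehydration at bay, and because either enantiotopic carbonyl group can react C5 becomes a stereocentre in racemic form.

**Step 3**
Reactants: 3 rac-3-(benzyloxy)-5-hydroxycyclohex-2-en-1-one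
Product: 4 rac-3,5-bis(benzyloxy)cyclohex-2-en-1-one
Conditions: BnOC(=NH)CCl3 (1.5 equiv), TfOH (5 mol %), CH2Cl2/cyclohexane, 0 °C → rt
Reagents that add atoms: benzyl 2,2,2-trichloroacetimidate, N=C(OCc1ccccc1)C(Cl)(Cl)Cl
Why: Acid-catalysed O-benzylation with a trichloroacetimidate, the usual base-free benzylation of β-hydroxy carbonyl compounds, avoids the E1cB loss of the C5 oxygen that alkoxide conditions would trigger, and any acid-induced migration of the enol ether between O1 and O3 is harmless because the material is still racemic.

**Step 4**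
Reactants: 4 rac-3,5-bis(benzyloxy)cyclohex-2-en-1-one
Product: 5 rac-3,5-bis(benzyloxy)-2-iodocyclohex-2-en-1-one
Conditions: NIS (1.1 equiv), TFA (10 mol %), MeCN, 0 °C → rt, dark
Reagents that add atoms: N-iodosuccinimide, O=C1CCC(=O)N1I
Why: Electrophilic α-iodination of a vinylogous ester: C2 is the only carbon that receives the push of O3, attack of I+ there gives an O3-stabilised cation, and loss of the C2 proton restores the conjugated system, while the benzyl ethers are inert to NIS in the dark.

**Step 5**
Reactants: 5 rac-3,5-bis(benzyloxy)-2-iodocyclohex-2-en-1-one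
Product: 6 (5S)-3,5-bis(benzyloxy)-2-iodocyclohex-2-en-1-one
Conditions: preparative SFC, immobilised amylose tris(3,5-dimethylphenylcarbamate) phase, CO2/i-PrOH, 35 °C
Reagents that add atoms: none
Why: Chromatographic enantiomer separation on a polysaccharide phase, placed after the last acidic step: the benzyl enol ether makes C1 and C3 constitutionally different, so C5 is a true and configurationally stable stereocentre here, the iodine atom allows assignment of (S) by anomalous-dispersion X-ray analysis, and the antipode can be racemised (cat. TsOH, BnOH, degenerate trans-etherification through the symmetric 1,3-dibenzyloxyallyl cation) and resubmitted.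

**Step 6**
Reactants: 7 4-bromo-1,2-bis(benzyloxy)benzene; 8 octa-1,7-diene
Product: 10 1,2-bis(benzyloxy)-4-(oct-7-en-1-yl)benzene, via B-(oct-7-en-1-yl)-9-BBN 9 (not isolated)
Conditions: 8 (5 equiv), 9-BBN (0.5 M in THF), 0 °C → rt, excess 8 stripped in vacuo; then 7, PdCl2(dppf)·CH2Cl2 (3 mol %), aq K3PO4, DMF/THF, 50 °C
Reagents that add atoms: 9-borabicyclo[3.3.1]nonane (9-BBN-H), B1C2CCCC1CCC2 (its boron bicycle stays in intermediate 9 only; 10 keeps one hydrogen of it)
Why: Hydroboration followed by B-alkyl Suzuki–Miyaura coupling: with the diene in excess 9-BBN adds once and at a terminal carbon, the primary alkylborane couples with the aryl bromide under Pd/dppf, and the untouched second terminal alkene is kept for step 7.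

**Step 7**
Reactants: 10 1,2-bis(benzyloxy)-4-(oct-7-en-1-yl)benzene; 6 (5S)-3,5-bis(benzyloxy)-2-iodocyclohex-2-en-1-one
Product: 12 (5S)-3,5-bis(benzyloxy)-2-{9-[3,4-bis(benzyloxy)phenyl]nonanoyl}cyclohex-2-en-1-one, via B-{8-[3,4-bis(benzyloxy)phenyl]octyl}-9-BBN 11 (not isolated)
Conditions: 10 (1.3 equiv), 9-BBN (0.5 M in THF, 1.3 equiv), 0 °C → rt; then added slowly to 6, Pd(PPh3)4 (5 mol %), K3PO4 (anhydrous powder, 3 equiv), CO (1–3 bar), dioxane/THF, rt; neutral work-up
Reagents that add atoms: carbon monoxide, [C-]#[O+]; 9-borabicyclo[3.3.1]nonane (9-BBN-H), B1C2CCCC1CCC2 (its boron bicycle stays in intermediate 11 only)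
Why: 9-BBN adds anti-Markovnikov to the terminal alkene of 10, so boron sits on the terminal CH2 of 11; Pd(0) inserts into the C2–I bond of 6, CO inserts into the Pd–C2 bond to give the ring-bound acylpalladium iodide, the phosphate-activated borate hands over its primary alkyl group, and reductive elimination forges the C(acyl)–CH2 bond, so that alkene, CO and ring are joined in one flask and the whole carbon skeleton and the tricarbonyl array are complete. The closest known reaction type is the carbonylative Suzuki–Miyaura coupling of 9-alkyl-9-BBN reagents with 1-iodoalkenes to α,β-unsaturated ketones. No ring is closed and no stereocentre is made; C5 lies across the ring from the reacting carbon and keeps its (S) configuration because the O3-benzyl ether stays in place and blocks the C1/C3 exchange. The selectivity needed is CO insertion before transmetalation (ketone instead of 2-alkyl enone): the Pd–C2 bond is flanked by C1=O and C3–OBn, which slows direct transmetalation, the O3 donor raises the migratory aptitude of C2, and CO saturation with slow addition of 11 at room temperature supports it. β-Hydride loss from the alkyl(acyl)palladium should be outrun by reductive elimination from the electron-poor acyl complex, and anhydrous K3PO4 is too weak a base and nucleophile to expel the benzyloxy groups at C5 or C3.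

**Step 8**
Reactants: 12 (5S)-3,5-bis(benzyloxy)-2-{9-[3,4-bis(benzyloxy)phenyl]nonanoyl}cyclohex-2-en-1-one
Product: 13 (5S)-2-[9-(3,4-dihydroxyphenyl)nonanoyl]-3,5-dihydroxycyclohex-2-en-1-one (target)
Conditions: H2 (1 bar), 20 % Pd(OH)2/C, EtOAc, rt; filtration under Ar, evaporation below 25 °C
Reagents that add atoms: none
Why: Catalytic hydrogenolysis of benzyl ethers: the two aryl, the one alkyl and the one enol benzyl ether all break at the benzylic C–O bond, so the C5–O bond and its (S) configuration are untouched, the hydrogen-bonded tetrasubstituted enol C=C is not reduced, and the neutral aprotic medium neither dehydrates the β-hydroxy ketone nor catalyses C1/C3 exchange while the enol drawn in the target is set free.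

**Compound list**
1 | phloroglucinol | Oc1cc(O)cc(O)c1 | starting material
2 | 5-hydroxycyclohexane-1,3-dione (dihydrophloroglucinol) | O=C1CC(O)CC(=O)C1 | intermediate
3 | rac-3-(benzyloxy)-5-hydroxycyclohex-2-en-1-one | O=C1C=C(OCc2ccccc2)CC(O)C1 | intermediate
4 | rac-3,5-bis(benzyloxy)cyclohex-2-en-1-one | O=C1C=C(OCc2ccccc2)CC(OCc2ccccc2)C1 | intermediate
5 | rac-3,5-bis(benzyloxy)-2-iodocyclohex-2-en-1-one | IC1=C(OCc2ccccc2)CC(OCc2ccccc2)CC1=O | intermediate
6 | (5S)-3,5-bis(benzyloxy)-2-iodocyclohex-2-en-1-one | IC1=C(OCc2ccccc2)C[C@H](OCc2ccccc2)CC1=O | intermediate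
7 | 4-bromo-1,2-bis(benzyloxy)benzene | Brc1ccc(OCc2ccccc2)c(OCc2ccccc2)c1 | starting material
8 | octa-1,7-diene | C=CCCCCC=C | starting material
9 | B-(oct-7-en-1-yl)-9-borabicyclo[3.3.1]nonane | C=CCCCCCCB1C2CCCC1CCC2 | intermediate (not isolated)
10 | 1,2-bis(benzyloxy)-4-(oct-7-en-1-yl)benzene | C=CCCCCCCc1ccc(OCc2ccccc2)c(OCc2ccccc2)c1 | intermediate
11 | B-{8-[3,4-bis(benzyloxy)phenyl]octyl}-9-borabicyclo[3.3.1]nonane | c1ccccc1COc1ccc(CCCCCCCCB2C3CCCC2CCC3)cc1OCc1ccccc1 | intermediate (not isolated)
12 | (5S)-3,5-bis(benzyloxy)-2-{9-[3,4-bis(benzyloxy)phenyl]nonanoyl}cyclohex-2-en-1-one | O=C(CCCCCCCCc1ccc(OCc2ccccc2)c(OCc2ccccc2)c1)C1=C(OCc2ccccc2)C[C@H](OCc2ccccc2)CC1=O | intermediate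
13 | (5S)-2-[9-(3,4-dihydroxyphenyl)nonanoyl]-3,5-dihydroxycyclohex-2-en-1-one | O=C(CCCCCCCCc1ccc(O)c(O)c1)C1=C(O)C[C@H](O)CC1=O | target

**Total step count:** 8. **Longest linear sequence:** 7 steps (1–5, 7, 8).

**Steps most likely to fail**

Step 7.
- Risks: coupling without CO uptake, β-hydride elimination from the alkylpalladium stage, or addition–elimination at C3 that strips the enol ether and so unlocks the C1/C3 exchange.
- Fallback: a stepwise union that sets out from 10 and 6 and comes back at 12.
- Linear-selective hydroformylation of 10 (Rh(acac)(CO)2/Xantphos, CO/H2, toluene, 80 °C) should give 9-[3,4-bis(benzyloxy)phenyl]nonanal F1, so CO is attached to the chain end first.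
- Nozaki–Hiyama–Kishi addition of 6 to this aldehyde (CrCl2, cat. NiCl2, DMF, rt; neutral and aldehyde-selective) should give (5S)-3,5-bis(benzyloxy)-2-{9-[3,4-bis(benzyloxy)phenyl]-1-hydroxynonyl}cyclohex-2-en-1-one F2 as a mixture of carbinol epimers.
- Oxidation with Dess–Martin periodinane (NaHCO3, CH2Cl2, 0 °C) removes the extra stereocentre and gives 12.

Step 8.
- Risks: sluggish cleavage of the secondary C5 benzyl ether, and during the long exposure loss of water across C5/C6 with aromatisation of the ring, air oxidation of the catechol and enol exchange.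
- Fallback: sets out from 12 and comes back at 13 without a new compound. It is a non-reductive Lewis-acid dealkylation (BCl3, pentamethylbenzene as benzyl-cation trap, CH2Cl2, −78 °C, quench with MeOH/CHCl3 at −78 °C).
- The price is an acidic quench, which is expected to speed up the C1/C3 exchange.

Step 3.
- Risks: acid-promoted β-elimination with aromatisation, and benzylation at C2 or at the carbonyl oxygen instead of O5.
- Fallback: sets out from 3 and comes back at 13, with a different hydrogenolysable group that is put on without acid or free benzyl cation.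
- BOMCl, i-Pr2NEt and cat. Bu4NI in CH2Cl2 at rt should give rac-3-(benzyloxy)-5-[(benzyloxy)methoxy]cyclohex-2-en-1-one F3.
- Iodination as in step 4 gives rac-3-(benzyloxy)-5-[(benzyloxy)methoxy]-2-iodocyclohex-2-en-1-one F4, and resolution as in step 5 gives its (5S)-enantiomer F5.
- Coupling with 11 and CO as in step 7 gives (5S)-3-(benzyloxy)-5-[(benzyloxy)methoxy]-2-{9-[3,4-bis(benzyloxy)phenyl]nonanoyl}cyclohex-2-en-1-one F6.
- The hydrogenolysis of step 8, in which the hemiacetal left at O5 collapses, leads to 13.

**Further compounds**
F1 | step 7 | 9-[3,4-bis(benzyloxy)phenyl]nonanal | O=CCCCCCCCCc1ccc(OCc2ccccc2)c(OCc2ccccc2)c1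
F2 | step 7 | (5S)-3,5-bis(benzyloxy)-2-{9-[3,4-bis(benzyloxy)phenyl]-1-hydroxynonyl}cyclohex-2-en-1-one (carbinol epimers) | OC(CCCCCCCCc1ccc(OCc2ccccc2)c(OCc2ccccc2)c1)C1=C(OCc2ccccc2)C[C@H](OCc2ccccc2)CC1=O
F0 | step 8 | none | none
F3 | step 3 | rac-3-(benzyloxy)-5-[(benzyloxy)methoxy]cyclohex-2-en-1-one | O=C1C=C(OCc2ccccc2)CC(OCOCc2ccccc2)C1
F4 | step 3 | rac-3-(benzyloxy)-5-[(benzyloxy)methoxy]-2-iodocyclohex-2-en-1-one | IC1=C(OCc2ccccc2)CC(OCOCc2ccccc2)CC1=O
F5 | step 3 | (5S)-3-(benzyloxy)-5-[(benzyloxy)methoxy]-2-iodocyclohex-2-en-1-one | IC1=C(OCc2ccccc2)C[C@H](OCOCc2ccccc2)CC1=O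
F6 | step 3 | (5S)-3-(benzyloxy)-5-[(benzyloxy)methoxy]-2-{9-[3,4-bis(benzyloxy)phenyl]nonanoyl}cyclohex-2-en-1-one | O=C(CCCCCCCCc1ccc(OCc2ccccc2)c(OCc2ccccc2)c1)C1=C(OCc2ccccc2)C[C@H](OCOCc2ccccc2)CC1=O
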